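The route builds ring B instead of decorating it. Four adjacent ring B carbons carry, in order, the diaryl ether oxygen, the Z-alkenyl carbon, the formyl carbon and the phenolic oxygen. The two oxygens are para and the last two ring carbons are CH. That pattern is a 2-oxygenated furan (both C–O carbons plus the CH=CH pair) fused onto a disubstituted alkyne. A furyl aryl ether that already holds ring A therefore adds to mono-protected butynedial, and the oxygen bridge opens. One operation gives the complete phenol with its two aldehyde carbons differentiated. Esterification with a syn diol fragment, cis-selective ring-closing metathesis and one acidic unmasking then deliver the 12-membered lactone.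

Key step: step 6

Assumption: the SMILES is taken literally, so ring A is bridged 1,3 (ester on C1, ether oxygen on C5, methyl on C2), the lactone has 12 ring atoms, the styrenyl alkene is Z and both carbinol carbons are S (a syn diol); C3 (allylic carbinol) and C4 (lactone carbinol bearing pentyl) are the locants of the nonene fragment.

Step 1
Reactants: 1 5-nitrofuran-2-carboxylic acid
Product: 2 tert-butyl 5-nitrofuran-2-carboxylate
Conditions: Cl3CC(=NH)O-t-Bu, CH2Cl2–cyclohexane, rt
Reagents that add atoms: tert-butyl 2,2,2-trichloroacetimidate, CC(C)(C)OC(=N)C(Cl)(Cl)Cl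
Why: O-tert-butylation of a carboxylic acid with a trichloroacetimidate: the fairly strong furoic acid protonates the imidate and captures the tert-butyl cation, giving an ester that acid can later remove without touching the ring A methyl ester.

Step 2
Reactants: 2 tert-butyl 5-nitrofuran-2-carboxylate; 3 methyl 5-hydroxy-2-methylbenzoate
Product: 4 tert-butyl 5-[3-(methoxycarbonyl)-4-methylphenoxy]furan-2-carboxylate
Conditions: K2CO3, DMF, 60 °C
Reagents that add atoms: none
Why: Nucleophilic aromatic substitution by addition–elimination: the nitro group at C5 of a 2-furoate is a proven leaving group because the anionic adduct is delocalised into the C2 ester, so the ring A phenoxide forms the furyl aryl ether bond under mild base that leaves both esters alone.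

Step 3
Reactants: 4 tert-butyl 5-[3-(methoxycarbonyl)-4-methylphenoxy]furan-2-carboxylate
Product: 5 5-[3-(methoxycarbonyl)-4-methylphenoxy]furan-2-carboxylic acid
Conditions: TFA–CH2Cl2, 0 °C → rt
Reagents that add atoms: none
Why: Acidolysis of a tert-butyl ester by loss of 2-methylpropene is orthogonal to the methyl benzoate, and the furan is still deactivated by its carboxyl group and therefore tolerates the acid.

Step 4
Reactants: 5 5-[3-(methoxycarbonyl)-4-methylphenoxy]furan-2-carboxylic acid
Product: 6 methyl 5-(furan-2-yloxy)-2-methylbenzoate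
Conditions: Ag2CO3 (10 mol %), AcOH (5 mol %), DMSO, 120 °C
Reagents that add atoms: none
Why: Silver-catalysed protodecarboxylation of a heteroaromatic carboxylic acid: the 5-aryloxy donor favours ipso metalation and protonation at C2, decarboxylation of 5-oxygenated 2-furoic acids is the classical entry to 2-oxygenated furans, and the nearly neutral medium spares the acid-sensitive product.

Step 5
Reactants: 7 3,3-diethoxyprop-1-yne
Product: 10 4,4-diethoxybut-2-ynal, via lithium acetylide 8 (not isolated), via hemiaminal alkoxide 9 (not isolated)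
Conditions: n-BuLi, THF, −78 °C; DMF, −78 → 0 °C; inverse quench into aq. KH2PO4/MTBE, 0 °C
Reagents that add atoms: N,N-dimethylformamide, CN(C)C=O
Why: Formylation of a lithium acetylide with DMF: the tetrahedral adduct persists until the inverse quench into phosphate buffer, which releases the ynal at a pH where neither conjugate addition of dimethylamine nor acetal hydrolysis competes.

Step 6
Reactants: 6 methyl 5-(furan-2-yloxy)-2-methylbenzoate; 10 4,4-diethoxybut-2-ynal
Product: 12 methyl 5-[3-(diethoxymethyl)-2-formyl-4-hydroxyphenoxy]-2-methylbenzoate, via oxanorbornadiene adduct 11 (not isolated)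
Conditions: 10 (1.2 equiv), PhMe (1 M), BHT (cat.), base-washed glassware, 25 → 60 °C; chromatography on Et3N-deactivated SiO2
Reagents that add atoms: none
Why: This is a normal-electron-demand Diels–Alder reaction of a 2-oxygenated furan with an acetylenic aldehyde followed by aromatising opening of the 7-oxanorbornadiene, the reaction type by which 2-alkoxyfurans are known to give hydroquinone monoethers. The aryloxy group places the largest HOMO coefficient on the unsubstituted furan α-carbon C5 and the formyl group places the largest LUMO coefficient on the acetal-bearing alkyne carbon, so that bond leads in an asynchronous [4+2] addition and the bond from furan C2 to the formyl-bearing alkyne carbon follows, closing the six-membered carbocycle of ring B in an intermolecular two-bond cycloaddition. Adduct 11 then unzips: its ketal-type bridgehead C–O bond heterolyses because the aryloxy oxygen stabilises the cation, the oxygen atom ends up on the hydrogen-bearing bridgehead, and removal of that hydrogen delivers the phenol, with strain release and aromaticity making the sequence irreversible. No stereocentre survives, since both bridgehead centres of racemic 11 become sp2 and 12 is achiral. The selectivity required is regiochemical (aryloxy beside the free formyl group, hydroxyl beside the acetal) and it is secured by the single donor on the diene and the single π-acceptor on the dienophile, the acetal carbon being electronically innocent. Acid is excluded because it would let the acetal equilibrate with the adjacent formyl group through a cyclic 1,3-diethoxyphthalan and erase the differentiation of the two carbons.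

Step 7
Reactants: 12 methyl 5-[3-(diethoxymethyl)-2-formyl-4-hydroxyphenoxy]-2-methylbenzoate
Product: 13 methyl 5-[3-(diethoxymethyl)-2-formyl-4-(methoxymethoxy)phenoxy]-2-methylbenzoate
Conditions: MOMCl, i-Pr2NEt, CH2Cl2, 0 °C → rt
Reagents that add atoms: chloromethyl methyl ether, COCCl
Why: Base-mediated O-alkylation of the phenol with chloromethyl methyl ether: the amine keeps the medium acid-free for the monoacetal, and an acetal-type ether is chosen so that phenol, allylic alcohol and formyl group can all be released in one final acid step instead of a harsh aryl ether cleavage.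

Step 8
Reactants: 13 methyl 5-[3-(diethoxymethyl)-2-formyl-4-(methoxymethoxy)phenoxy]-2-methylbenzoate
Product: 14 methyl 5-[3-(diethoxymethyl)-2-ethenyl-4-(methoxymethoxy)phenoxy]-2-methylbenzoate
Conditions: Ph3PCH3Br, KO-t-Bu, THF, 0 °C → rt
Reagents that add atoms: methyltriphenylphosphonium bromide, C[P+](c1ccccc1)(c1ccccc1)c1ccccc1.[Br-]
Why: Wittig methylenation: the small non-stabilised ylide reaches the di-ortho-substituted aldehyde, the only carbonyl group reactive enough, while benzoate, acetal and MOM ether are inert.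

Step 9
Reactants: 14 methyl 5-[3-(diethoxymethyl)-2-ethenyl-4-(methoxymethoxy)phenoxy]-2-methylbenzoate
Product: 15 5-[3-(diethoxymethyl)-2-ethenyl-4-(methoxymethoxy)phenoxy]-2-methylbenzoic acid
Conditions: LiOH, THF–MeOH–H2O, 50 °C; then 1 M HCl to pH 4–5, 0 °C
Reagents that add atoms: lithium hydroxide, [Li+].[OH-]
Why: Saponification (acyl–oxygen cleavage) of the single ester, slowed only slightly by the ortho methyl group, under conditions to which acetal, MOM ether and styrene are inert, followed by cold acidification that stops short of acetal hydrolysis.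

Step 10
Reactants: 16 prop-2-en-1-ol (allyl alcohol)
Product: 17 3-(methoxymethoxy)prop-1-ene
Conditions: MOMCl, i-Pr2NEt, CH2Cl2, 0 °C → rt; distillation
Reagents that add atoms: chloromethyl methyl ether, COCCl
Why: Straightforward O-alkylation of a primary alcohol with chloromethyl methyl ether gives the volatile ether, which is purified by distillation.

Step 11
Reactants: 17 3-(methoxymethoxy)prop-1-ene; 18 (+)-B-methoxydiisopinocampheylborane (from (−)-α-pinene); 19 hexanal
Product: 24 (3S,4S)-3-(methoxymethoxy)non-1-en-4-ol, via allyllithium 20 (not isolated), via borate complex 21 (not isolated), via allylborane 22 (not isolated), via borinate ester 23 (not isolated)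
Conditions: s-BuLi, THF, −78 °C; 18, −78 °C; BF3·OEt2, then 19, −78 °C → rt; NaOH, H2O2
Reagents that add atoms: none
Why: Brown asymmetric alkoxyallylboration: lithiation gives the internally chelated Z allyl anion, the derived (Z)-γ-alkoxyallylborane adds through a closed chair transition state that converts Z geometry into the syn relationship of C3 and C4, and the isopinocampheyl groups derived from (−)-α-pinene select the aldehyde face that gives 4S and therefore 3S, with the two oxygens differentiated from the outset.

Step 12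
Reactants: 15 5-[3-(diethoxymethyl)-2-ethenyl-4-(methoxymethoxy)phenoxy]-2-methylbenzoic acid; 24 (3S,4S)-3-(methoxymethoxy)non-1-en-4-ol
Product: 26 (3S,4S)-3-(methoxymethoxy)non-1-en-4-yl 5-[3-(diethoxymethyl)-2-ethenyl-4-(methoxymethoxy)phenoxy]-2-methylbenzoate, via mixed anhydride 25 (not isolated)
Conditions: 2,4,6-Cl3C6H2COCl, Et3N, THF, rt; then 24, DMAP, PhMe, rt → 40 °C
Reagents that add atoms: none
Why: Yamaguchi esterification: DMAP attacks the less hindered carbonyl of the mixed anhydride and transfers the ring A acyl group to O4, so the C4–O bond is never broken and both stereocentres are retained under non-acidic conditions.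

Step 13
Reactants: 26 (3S,4S)-3-(methoxymethoxy)non-1-en-4-yl 5-[3-(diethoxymethyl)-2-ethenyl-4-(methoxymethoxy)phenoxy]-2-methylbenzoate
Product: 27 protected (Z)-macrolactone (target ring system with CH(OEt)2 in place of CHO on ring B and MOM ethers on the phenol and on O3; C3 and C4 both S)
Conditions: Ru(NO3)(=CH-C6H4-2-O-i-Pr)(L), L = cyclometalated 1-(adamantan-1-yl)-3-(2,6-diisopropylphenyl)imidazolidin-2-ylidene (Z-selective Grubbs catalyst, 10 mol %), ClCH2CH2Cl (3 mM), 60 °C, static vacuum
Reagents that add atoms: none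
Why: Kinetically Z-selective macrocyclic ring-closing metathesis: in the side-bound ruthenacyclobutane of the chelated catalyst both substituents point away from the N-aryl group so that cycloreversion releases the cis alkene, removal of ethene drives closure of the 12-membered ring, and the fully masked substrate offers no protic or carbonyl group to the catalyst.

Step 14
Reactants: 27 protected (Z)-macrolactone
Product: 28 target CNP0238900.1
Conditions: 3 M aq. HCl–THF, 40 °C
Reagents that add atoms: water, O
Why: Acid-catalysed hydrolysis of three acetal-type groups in one operation: the aryl acetal and the phenolic MOM ether fall first, and the resulting hydrogen-bonded, electron-poor salicylaldehyde ring, twisted out of conjugation with the cis alkene, disfavours ionisation at allylic C3 while the slower aliphatic MOM ether is cleaved, so alkene geometry and both S centres are kept.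

Compound list
1 | 5-nitrofuran-2-carboxylic acid | OC(=O)c1ccc(o1)[N+](=O)[O-] | starting material
2 | tert-butyl 5-nitrofuran-2-carboxylate | CC(C)(C)OC(=O)c1ccc(o1)[N+](=O)[O-] | intermediate
3 | methyl 5-hydroxy-2-methylbenzoate | COC(=O)c1cc(O)ccc1C | starting material
4 | tert-butyl 5-[3-(methoxycarbonyl)-4-methylphenoxy]furan-2-carboxylate | COC(=O)c1cc(Oc2ccc(o2)C(=O)OC(C)(C)C)ccc1C | intermediate
5 | 5-[3-(methoxycarbonyl)-4-methylphenoxy]furan-2-carboxylic acid | COC(=O)c1cc(Oc2ccc(o2)C(O)=O)ccc1C | intermediate
6 | methyl 5-(furan-2-yloxy)-2-methylbenzoate | COC(=O)c1cc(Oc2ccco2)ccc1C | intermediate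
7 | 3,3-diethoxyprop-1-yne | CCOC(OCC)C#C | starting material
8 | (3,3-diethoxyprop-1-yn-1-yl)lithium (not isolated) | CCOC(OCC)C#C[Li] | intermediate
9 | lithium 1-(dimethylamino)-4,4-diethoxybut-2-yn-1-olate (not isolated) | CCOC(OCC)C#CC([O-])N(C)C.[Li+] | intermediate
10 | 4,4-diethoxybut-2-ynal | CCOC(OCC)C#CC=O | intermediate
11 | methyl 5-{[3-(diethoxymethyl)-2-formyl-7-oxabicyclo[2.2.1]hepta-2,5-dien-1-yl]oxy}-2-methylbenzoate (racemic, not isolated) | CCOC(OCC)C1=C(C=O)C2(Oc3ccc(C)c(c3)C(=O)OC)OC1C=C2 | intermediate
12 | methyl 5-[3-(diethoxymethyl)-2-formyl-4-hydroxyphenoxy]-2-methylbenzoate | COC(=O)c1cc(Oc2ccc(O)c(C(OCC)OCC)c2C=O)ccc1C | intermediate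
13 | methyl 5-[3-(diethoxymethyl)-2-formyl-4-(methoxymethoxy)phenoxy]-2-methylbenzoate | COC(=O)c1cc(Oc2ccc(OCOC)c(C(OCC)OCC)c2C=O)ccc1C | intermediate
14 | methyl 5-[3-(diethoxymethyl)-2-ethenyl-4-(methoxymethoxy)phenoxy]-2-methylbenzoate | COC(=O)c1cc(Oc2ccc(OCOC)c(C(OCC)OCC)c2C=C)ccc1C | intermediate
15 | 5-[3-(diethoxymethyl)-2-ethenyl-4-(methoxymethoxy)phenoxy]-2-methylbenzoic acid | OC(=O)c1cc(Oc2ccc(OCOC)c(C(OCC)OCC)c2C=C)ccc1C | intermediate
16 | prop-2-en-1-ol | OCC=C | starting material
17 | 3-(methoxymethoxy)prop-1-ene | COCOCC=C | intermediate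
18 | (+)-B-methoxydiisopinocampheylborane | COB([C@H]1C[C@H]2C[C@@H]([C@@H]1C)C2(C)C)[C@H]1C[C@H]2C[C@@H]([C@@H]1C)C2(C)C | starting material
19 | hexanal | CCCCCC=O | starting material
20 | (Z)-[3-(methoxymethoxy)prop-2-en-1-yl]lithium (not isolated) | [Li]C/C=C\OCOC | intermediate
21 | lithium methoxy[(Z)-3-(methoxymethoxy)allyl]diisopinocampheylborate (not isolated) | [Li+].COCO/C=C\C[B-](OC)([C@H]1C[C@H]2C[C@@H]([C@@H]1C)C2(C)C)[C@H]1C[C@H]2C[C@@H]([C@@H]1C)C2(C)C | intermediate
22 | [(Z)-3-(methoxymethoxy)allyl]diisopinocampheylborane (not isolated) | COCO/C=C\CB([C@H]1C[C@H]2C[C@@H]([C@@H]1C)C2(C)C)[C@H]1C[C@H]2C[C@@H]([C@@H]1C)C2(C)C | intermediate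
23 | (3S,4S)-3-(methoxymethoxy)non-1-en-4-yl diisopinocampheylborinate (not isolated) | CCCCC[C@H](OB([C@H]1C[C@H]2C[C@@H]([C@@H]1C)C2(C)C)[C@H]1C[C@H]2C[C@@H]([C@@H]1C)C2(C)C)[C@@H](OCOC)C=C | intermediate
24 | (3S,4S)-3-(methoxymethoxy)non-1-en-4-ol | CCCCC[C@H](O)[C@@H](OCOC)C=C | intermediate
25 | mixed anhydride of 15 and 2,4,6-trichlorobenzoic acid (not isolated) | Cc1ccc(Oc2ccc(OCOC)c(C(OCC)OCC)c2C=C)cc1C(=O)OC(=O)c1c(Cl)cc(Cl)cc1Cl | intermediate
26 | (3S,4S)-3-(methoxymethoxy)non-1-en-4-yl 5-[3-(diethoxymethyl)-2-ethenyl-4-(methoxymethoxy)phenoxy]-2-methylbenzoate | CCCCC[C@H](OC(=O)c1cc(Oc2ccc(OCOC)c(C(OCC)OCC)c2C=C)ccc1C)[C@@H](OCOC)C=C | intermediate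
27 | protected (Z)-macrolactone: 12-membered lactone, ring B bearing CH(OEt)2 and OMOM, O3 as MOM ether, C3 and C4 both S | CCCCC[C@@H]1OC(=O)c2cc(ccc2C)Oc2ccc(OCOC)c(C(OCC)OCC)c2/C=C\[C@@H]1OCOC | intermediate
28 | CNP0238900.1: 12-membered lactone of the ring A C1 carboxyl (2-methyl, 5-aryloxy) with the (S)-carbinol bearing n-pentyl, next to the free (S)-allylic carbinol, joined by a Z CH=CH unit to ring B (aryloxy, alkenyl, CHO, OH on four adjacent carbons) | CCCCC[C@@H]1OC(=O)c2cc(ccc2C)Oc2ccc(O)c(C=O)c2/C=C\[C@@H]1O | target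

Total step count: 14. Longest linear sequence: 11 steps (1, 2, 3, 4, 6, 7, 8, 9, 12, 13, 14).

Steps most likely to fail

1. Step 6.
- What may go wrong: an aryloxyfuran is a weaker donor than an alkoxyfuran, so cycloaddition may be slow. Ynal polymerisation, conjugate addition at furan C5 without ring closure, or phenol-catalysed scrambling of the acetal onto the neighbouring formyl group may then compete.
- Fallback (sets out from 10, returns at 13): ring B is still built from the ynal, but with a well-documented diene, and the diaryl ether is made afterwards.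
- Ynal 10 is combined with commercial 2-(trimethylsilyloxy)furan, which obeys the same donor/acceptor pairing. This gives 2-(diethoxymethyl)-3-hydroxy-6-(trimethylsilyloxy)benzaldehyde F1.
- Buffered fluoride (Bu4NF, AcOH, THF, 0 °C) releases 2-(diethoxymethyl)-3,6-dihydroxybenzaldehyde F2.
- One equivalent of MOMCl with i-Pr2NEt caps the hydroxyl beside the acetal, because the other hydroxyl is tied up in a hydrogen bond to the formyl group. This gives 2-(diethoxymethyl)-6-hydroxy-3-(methoxymethoxy)benzaldehyde F3.
- Chan–Lam coupling of F3 with commercial [3-(methoxycarbonyl)-4-methylphenyl]boronic acid (Cu(OAc)2, pyridine, 4 Å MS, CH2Cl2, air) gives 13.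

2. Step 13.
- What may go wrong: the styrene is flanked by two ortho substituents and the partner alkene is allylically branched. Metallacycle formation may therefore be slower than catalyst decay, oligomerisation may compete, and secondary metathesis would erode the cis geometry.
- Fallback (sets out from 13, returns at 27): the cis alkene is fixed before ring closure by alkyne semihydrogenation, and the ring is closed at the ester bond.
- Aldehyde 13 is homologated with the Ohira–Bestmann reagent (K2CO3, MeOH) to methyl 5-[3-(diethoxymethyl)-2-ethynyl-4-(methoxymethoxy)phenoxy]-2-methylbenzoate F4.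
- The partner comes from commercial tert-butyldimethylsilyl (S)-glycidyl ether. Opening with n-BuMgBr/CuI gives (S)-1-(tert-butyldimethylsilyloxy)heptan-2-ol F5. 4-Methoxybenzyl trichloroacetimidate with La(OTf)3 (cat.) gives (S)-1-(tert-butyldimethylsilyloxy)-2-(4-methoxybenzyloxy)heptane F6. Bu4NF gives (S)-2-(4-methoxybenzyloxy)heptan-1-ol F7. Dess–Martin oxidation gives (S)-2-(4-methoxybenzyloxy)heptanal F8.
- The alkynylzinc reagent from F4 (LiN(SiMe3)2, THF, −78 °C, then ZnBr2) adds to F8 under chelation control and should give the syn (3S,4S) propargylic alcohol F9.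
- MOMCl/i-Pr2NEt gives the C3 MOM ether F10, and DDQ (CH2Cl2, pH 7 buffer) frees O4 to give the alkynyl C4 alcohol F11.
- H2 over Pd/CaCO3 poisoned with Pb(OAc)2 (Lindlar catalyst) with quinoline gives the (Z)-alkenyl hydroxy ester F12, and LiOH gives the (Z)-seco acid F13.
- Yamaguchi macrolactonisation (2,4,6-Cl3C6H2COCl, Et3N; slow addition to DMAP, PhMe, high dilution) gives 27.

3. Step 14.
- What may go wrong: the prolonged acid needed for the aliphatic MOM ether may trigger ionisation of the allylic C3–O bond, leading to cis to trans isomerisation or allylic transposition. It may also cause capture of the C3 hydroxyl by the neighbouring formyl group as a seven-membered cyclic acetal, or migration of the acyl group from O4 to O3.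
- Fallback (sets out from 26, returns at 28): the acid step is moved ahead of ring closure, where the allylic alcohol is only a simple vinyl carbinol, and the final unmasking is done with fluoride.
- Diene 26 is treated with 3 M aq. HCl–THF to give the fully deprotected diene (3S,4S)-3-hydroxynon-1-en-4-yl 5-(2-ethenyl-3-formyl-4-hydroxyphenoxy)-2-methylbenzoate F14.
- TBSOTf/2,6-lutidine gives the bis(tert-butyldimethylsilyl) ether F15.
- The Z-selective ring closure of step 13, which tolerates the slimmer free formyl group, gives the bis-silylated (Z)-macrolactone F16.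
- HF·pyridine buffered with pyridine (THF, 0 °C) gives 28.

Further compounds
F1 | step 6 | 2-(diethoxymethyl)-3-hydroxy-6-(trimethylsilyloxy)benzaldehyde | CCOC(OCC)c1c(O)ccc(O[Si](C)(C)C)c1C=O
F2 | step 6 | 2-(diethoxymethyl)-3,6-dihydroxybenzaldehyde | CCOC(OCC)c1c(O)ccc(O)c1C=O
F3 | step 6 | 2-(diethoxymethyl)-6-hydroxy-3-(methoxymethoxy)benzaldehyde | CCOC(OCC)c1c(OCOC)ccc(O)c1C=O
F4 | step 13 | methyl 5-[3-(diethoxymethyl)-2-ethynyl-4-(methoxymethoxy)phenoxy]-2-methylbenzoate | COC(=O)c1cc(Oc2ccc(OCOC)c(C(OCC)OCC)c2C#C)ccc1C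
F5 | step 13 | (S)-1-(tert-butyldimethylsilyloxy)heptan-2-ol | CCCCC[C@H](O)CO[Si](C)(C)C(C)(C)C
F6 | step 13 | (S)-1-(tert-butyldimethylsilyloxy)-2-(4-methoxybenzyloxy)heptane | CCCCC[C@H](OCc1ccc(OC)cc1)CO[Si](C)(C)C(C)(C)C
F7 | step 13 | (S)-2-(4-methoxybenzyloxy)heptan-1-ol | CCCCC[C@H](OCc1ccc(OC)cc1)CO
F8 | step 13 | (S)-2-(4-methoxybenzyloxy)heptanal | CCCCC[C@H](OCc1ccc(OC)cc1)C=O
F9 | step 13 | methyl 5-{3-(diethoxymethyl)-2-[(3S,4S)-3-hydroxy-4-(4-methoxybenzyloxy)non-1-yn-1-yl]-4-(methoxymethoxy)phenoxy}-2-methylbenzoate | CCCCC[C@H](OCc1ccc(OC)cc1)[C@@H](O)C#Cc1c(Oc2ccc(C)c(c2)C(=O)OC)ccc(OCOC)c1C(OCC)OCC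
F10 | step 13 | methyl 5-{3-(diethoxymethyl)-2-[(3S,4S)-4-(4-methoxybenzyloxy)-3-(methoxymethoxy)non-1-yn-1-yl]-4-(methoxymethoxy)phenoxy}-2-methylbenzoate | CCCCC[C@H](OCc1ccc(OC)cc1)[C@@H](OCOC)C#Cc1c(Oc2ccc(C)c(c2)C(=O)OC)ccc(OCOC)c1C(OCC)OCC
F11 | step 13 | methyl 5-{3-(diethoxymethyl)-2-[(3S,4S)-4-hydroxy-3-(methoxymethoxy)non-1-yn-1-yl]-4-(methoxymethoxy)phenoxy}-2-methylbenzoate | CCCCC[C@H](O)[C@@H](OCOC)C#Cc1c(Oc2ccc(C)c(c2)C(=O)OC)ccc(OCOC)c1C(OCC)OCC
F12 | step 13 | methyl 5-{3-(diethoxymethyl)-2-[(1Z,3S,4S)-4-hydroxy-3-(methoxymethoxy)non-1-en-1-yl]-4-(methoxymethoxy)phenoxy}-2-methylbenzoate | CCCCC[C@H](O)[C@@H](OCOC)/C=C\c1c(Oc2ccc(C)c(c2)C(=O)OC)ccc(OCOC)c1C(OCC)OCC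
F13 | step 13 | 5-{3-(diethoxymethyl)-2-[(1Z,3S,4S)-4-hydroxy-3-(methoxymethoxy)non-1-en-1-yl]-4-(methoxymethoxy)phenoxy}-2-methylbenzoic acid | CCCCC[C@H](O)[C@@H](OCOC)/C=C\c1c(Oc2ccc(C)c(c2)C(=O)O)ccc(OCOC)c1C(OCC)OCC
F14 | step 14 | (3S,4S)-3-hydroxynon-1-en-4-yl 5-(2-ethenyl-3-formyl-4-hydroxyphenoxy)-2-methylbenzoate | CCCCC[C@H](OC(=O)c1cc(Oc2ccc(O)c(C=O)c2C=C)ccc1C)[C@@H](O)C=C
F15 | step 14 | (3S,4S)-3-(tert-butyldimethylsilyloxy)non-1-en-4-yl 5-[4-(tert-butyldimethylsilyloxy)-2-ethenyl-3-formylphenoxy]-2-methylbenzoate | CCCCC[C@H](OC(=O)c1cc(Oc2ccc(O[Si](C)(C)C(C)(C)C)c(C=O)c2C=C)ccc1C)[C@@H](O[Si](C)(C)C(C)(C)C)C=C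
F16 | step 14 | bis(tert-butyldimethylsilyl) ether of 28 (phenol and O3 silylated, Z alkene, C3 and C4 both S) | CCCCC[C@@H]1OC(=O)c2cc(ccc2C)Oc2ccc(O[Si](C)(C)C(C)(C)C)c(C=O)c2/C=C\[C@@H]1O[Si](C)(C)C(C)(C)C
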